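**Plan**

Ring numbering: C1 carries the benzylic carbon C7, C2/C3/C6 carry Br, C4/C5 carry OH.
Retrosynthesis cuts the C–Br bonds first: C2–Br goes back through the amine to a nitro group, and C3–Br and C6–Br go back to C–H (electrophilic bromination).
Next, in each ring, C1–C2 and C2–C3 are cut: C2 returns to nitromethane and a 4-pyranone remains. Last, the C7–O–C7' ether is cut to two kojic acid units.
Enabling feature: C7–C1–C6–C5(O)–C4(O)–C3 of each ring is kojic acid's CH2–C2–C3–C4(=O)–C5(O)–C6 in the same order; only C2 is missing, and it sits where the pyranone ring oxygen O1 is.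
Forward: the ether chain is joined first, both benzene rings then arise together in one [5+1] operation, and bromine is placed at C6, C3 and C2 in that order before the acetals are removed.
Stereochemistry: none; the target is achiral, with no stereocentre or double-bond geometry to set.

Key step: step 4

Assumption: the molecule is twofold symmetric, so from step 4 on every reaction acts once on each ring, and reagent amounts are meant per molecule (twofold per ring).

**Route**

Step 1
Reactants: 1 kojic acid; 2 chloromethyl methyl ether
Product: 3 2-(hydroxymethyl)-5-(methoxymethoxy)-4H-pyran-4-one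
Conditions: MOMCl (1.05 equiv), K2CO3, DMF, 0 °C to rt
Reagents that add atoms: chloromethyl methyl ether (compound 2), COCCl
Why: Only the enolic 5-OH of kojic acid (pKa about 8) is ionised by carbonate, so this Williamson-type acetal protection occurs on the ring oxygen and leaves the primary alcohol free.

Step 2
Reactants: 3 2-(hydroxymethyl)-5-(methoxymethoxy)-4H-pyran-4-one (half of the material)
Product: 4 2-(bromomethyl)-5-(methoxymethoxy)-4H-pyran-4-one
Conditions: CBr4, PPh3, CH2Cl2, 0 °C
Reagents that add atoms: tetrabromomethane, BrC(Br)(Br)Br
Why: The Appel reaction turns the primary alcohol into the bromide under neutral conditions that spare the acid-labile MOM acetal and the pyranone.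

Step 3
Reactants: 3 2-(hydroxymethyl)-5-(methoxymethoxy)-4H-pyran-4-one; 4 2-(bromomethyl)-5-(methoxymethoxy)-4H-pyran-4-one
Product: 5 bis{[5-(methoxymethoxy)-4-oxo-4H-pyran-2-yl]methyl} ether
Conditions: NaH (1.05 equiv), THF/DMF, 0 °C; then 4, 0 °C to rt
Reagents that add atoms: none
Why: In this Williamson ether synthesis the sodium alkoxide of 3 displaces bromide from the activated CH2Br of 4 (allylic and vinylogous to the ring carbonyl) by SN2 at low temperature, faster than it can add to the pyranone ring.

Step 4
Reactants: 5 bis{[5-(methoxymethoxy)-4-oxo-4H-pyran-2-yl]methyl} ether; 6 nitromethane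
Product: 7 bis[5-hydroxy-4-(methoxymethoxy)-2-nitrobenzyl] ether
Conditions: MeNO2 (10 equiv), KOtBu (6 equiv), tBuOH/THF, rt then 70 °C, dark; AcOH quench at 0 °C
Reagents that add atoms: nitromethane (compound 6), C[N+](=O)[O-]
Why: The nitronate of 6 adds in Michael fashion to an alpha-carbon of each pyranone (the unsubstituted C6 or C2), the adduct opens by beta-elimination of the ring oxygen to a 1,3-dicarbonyl enolate, and the nitromethyl carbanion attacks the freed carbonyl in an intramolecular Henry reaction, after which loss of water aromatises the ring to the 4-nitrophenoxide. The closest known reaction type is the nitromethane/KOtBu conversion of 2,6-dialkyl-4-pyranones into 3,5-dialkyl-4-nitrophenols, together with the related condensation of pyrylium salts with nitromethane to nitrobenzenes. Each of the two benzene rings closes by a 6-exo-trig addition of the nitronate carbon to a C=O group, so that C1–C2 and C2–C3 are formed, one in the Michael step and one in the Henry step. No stereocentre is created. The step needs ring transformation to outrun simple Michael addition and base degradation: the MOM ether keeps the pyranone un-ionised and electrophilic, excess nitromethane levels the base to the nitronate so that the CH2–O–CH2 linker is not deprotonated, and aromatisation to a push-pull 4-nitrophenoxide makes the sequence irreversible and tames the 2-nitrobenzylic C–H of the product. Regiochemistry needs no control because attack at either alpha-carbon leads to the same arene, in which the pyranone C=O ends as the C5 hydroxyl para to the nitro group at C2.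

Step 5
Reactants: 7 bis[5-hydroxy-4-(methoxymethoxy)-2-nitrobenzyl] ether
Product: 8 bis[2-bromo-3-hydroxy-4-(methoxymethoxy)-6-nitrobenzyl] ether
Conditions: NBS (2.1 equiv), DMF, 0 °C to rt, dark
Reagents that add atoms: N-bromosuccinimide, O=C1CCC(=O)N1Br
Why: Electrophilic aromatic bromination is steered by the free phenol to its only open ortho position (C6, meta to the nitro group), while C3, which is ortho to NO2 and meta to OH, stays untouched and the neutral succinimide by-product spares the MOM ether.

Step 6
Reactants: 8 bis[2-bromo-3-hydroxy-4-(methoxymethoxy)-6-nitrobenzyl] ether; 2 chloromethyl methyl ether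
Product: 9 bis[2-bromo-3,4-bis(methoxymethoxy)-6-nitrobenzyl] ether
Conditions: MOMCl (3 equiv), K2CO3, DMF, rt, dark
Reagents that add atoms: chloromethyl methyl ether (compound 2), COCCl
Why: Williamson-type acetal protection of the acidic bromonitrophenol masks the oxygen para to nitrogen, so that the later aminophenol cannot be oxidised to a quinone imine by NBS or form a quinone diazide on diazotisation.

Step 7
Reactants: 9 bis[2-bromo-3,4-bis(methoxymethoxy)-6-nitrobenzyl] ether
Product: 10 bis[6-amino-2-bromo-3,4-bis(methoxymethoxy)benzyl] ether
Conditions: Fe powder, NH4Cl, EtOH/H2O (4:1), 70 °C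
Reagents that add atoms: none
Why: The Béchamp-type iron reduction at near-neutral pH reduces nitro groups selectively and leaves the aryl bromides, the MOM acetals and the benzylic ether intact.

Step 8
Reactants: 10 bis[6-amino-2-bromo-3,4-bis(methoxymethoxy)benzyl] ether
Product: 11 bis[2-amino-3,6-dibromo-4,5-bis(methoxymethoxy)benzyl] ether
Conditions: NBS (2.05 equiv), MeCN, −10 °C to 0 °C; used without storage
Reagents that add atoms: N-bromosuccinimide, O=C1CCC(=O)N1Br
Why: Electrophilic aromatic bromination occurs at the single remaining ring C–H (C3), which is ortho to both the amino group and an acetal oxygen, so the regiochemistry is unambiguous and mild, cold conditions suffice.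

Step 9
Reactants: 11 bis[2-amino-3,6-dibromo-4,5-bis(methoxymethoxy)benzyl] ether
Product: 13 bis[2,3,6-tribromo-4,5-bis(methoxymethoxy)benzyl] ether, via bis(diazonium) dibromide 12 (not isolated)
Conditions: tBuONO (3 equiv), CuBr2 (2.5 equiv), MeCN, 0 °C to 60 °C; 11 added slowly to the CuBr2/nitrite mixture
Reagents that add atoms: copper dibromide CuBr2, [Cu+2].[Br-].[Br-]; tert-butyl nitrite, CC(C)(C)ON=O (one nitrogen per ring of 12, lost again as N2)
Why: In this non-aqueous Sandmeyer reaction the alkyl nitrite diazotises the hindered amine in situ, and the aryl radical formed on loss of N2 is trapped by bromine-atom transfer from CuBr2, which is kept concentrated so that trapping outruns hydrogen abstraction from the neighbouring CH2–O–CH2 group.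

Step 10
Reactants: 13 bis[2,3,6-tribromo-4,5-bis(methoxymethoxy)benzyl] ether
Product: 14 bis(2,3,6-tribromo-4,5-dihydroxybenzyl) ether (target)
Conditions: TFA/CH2Cl2 (1:4), H2O (10 equiv), 0 °C to rt
Reagents that add atoms: none
Why: Acid-catalysed acetal hydrolysis frees the four phenols, since the electron-poor bromophenols are good leaving groups from the protonated MOM groups, and the cold, non-nucleophilic medium offers no alcohol that could exchange into the benzylic ether.

**Compound list**

1 | kojic acid, 5-hydroxy-2-(hydroxymethyl)-4H-pyran-4-one | O=c1cc(CO)occ1O | starting material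
2 | chloromethyl methyl ether | COCCl | starting material
3 | 2-(hydroxymethyl)-5-(methoxymethoxy)-4H-pyran-4-one | COCOc1coc(CO)cc1=O | intermediate
4 | 2-(bromomethyl)-5-(methoxymethoxy)-4H-pyran-4-one | COCOc1coc(CBr)cc1=O | intermediate
5 | bis{[5-(methoxymethoxy)-4-oxo-4H-pyran-2-yl]methyl} ether | COCOc1coc(COCc2cc(=O)c(OCOC)co2)cc1=O | intermediate
6 | nitromethane | C[N+](=O)[O-] | starting material
7 | bis[5-hydroxy-4-(methoxymethoxy)-2-nitrobenzyl] ether | O(Cc1cc(O)c(OCOC)cc1[N+](=O)[O-])Cc1cc(O)c(OCOC)cc1[N+](=O)[O-] | intermediate
8 | bis[2-bromo-3-hydroxy-4-(methoxymethoxy)-6-nitrobenzyl] ether | O(Cc1c(Br)c(O)c(OCOC)cc1[N+](=O)[O-])Cc1c(Br)c(O)c(OCOC)cc1[N+](=O)[O-] | intermediate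
9 | bis[2-bromo-3,4-bis(methoxymethoxy)-6-nitrobenzyl] ether | O(Cc1c(Br)c(OCOC)c(OCOC)cc1[N+](=O)[O-])Cc1c(Br)c(OCOC)c(OCOC)cc1[N+](=O)[O-] | intermediate
10 | bis[6-amino-2-bromo-3,4-bis(methoxymethoxy)benzyl] ether | O(Cc1c(Br)c(OCOC)c(OCOC)cc1N)Cc1c(Br)c(OCOC)c(OCOC)cc1N | intermediate
11 | bis[2-amino-3,6-dibromo-4,5-bis(methoxymethoxy)benzyl] ether | O(Cc1c(Br)c(OCOC)c(OCOC)c(Br)c1N)Cc1c(Br)c(OCOC)c(OCOC)c(Br)c1N | intermediate
12 | 2,2'-[oxybis(methylene)]bis[3,6-dibromo-4,5-bis(methoxymethoxy)benzenediazonium] dibromide | O(Cc1c(Br)c(OCOC)c(OCOC)c(Br)c1[N+]#N)Cc1c(Br)c(OCOC)c(OCOC)c(Br)c1[N+]#N.[Br-].[Br-] | intermediate (not isolated)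
13 | bis[2,3,6-tribromo-4,5-bis(methoxymethoxy)benzyl] ether | O(Cc1c(Br)c(OCOC)c(OCOC)c(Br)c1Br)Cc1c(Br)c(OCOC)c(OCOC)c(Br)c1Br | intermediate
14 | bis(2,3,6-tribromo-4,5-dihydroxybenzyl) ether | Oc1c(O)c(Br)c(COCc2c(Br)c(O)c(O)c(Br)c2Br)c(Br)c1Br | target

**Step count and risks**

Total steps: 10. Longest linear sequence: 10 steps (1 → 3 → 4 → 5 → 7 → 8 → 9 → 10 → 11 → 13 → 14; compound 3 feeds both step 2 and step 3).

The three steps most likely to fail:

Step 4. Two ring transformations must succeed in one molecule in hot base. The nitronate may add without the second, ring-closing Henry step following, or the half-converted material may be degraded at its CH2–O–CH2 linker before the second ring has formed. The fallback changes the order of events: the ring is built on the monomer and the ether is formed afterwards under neutral conditions. It sets out from 3 and returns to the route at 9.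
- Compound 3 is treated with nitromethane 6 and KOtBu as in step 4 to give 5-(hydroxymethyl)-2-(methoxymethoxy)-4-nitrophenol F1.
- NBS in DMF brominates ortho to the phenol to give 2-bromo-3-(hydroxymethyl)-6-(methoxymethoxy)-4-nitrophenol F2.
- Phenol-selective protection with 2 and K2CO3 gives [2-bromo-3,4-bis(methoxymethoxy)-6-nitrophenyl]methanol F3.
- Half of F3 is converted with CBr4/PPh3 into 2-bromo-3,4-bis(methoxymethoxy)-6-nitrobenzyl bromide F4.
- F3 and F4 are joined with Ag2O in CH2Cl2 over molecular sieves, a silver-assisted etherification that avoids nitrobenzyl anion chemistry, to give 9.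

Step 9. The aryl radical formed on loss of N2 is flanked by bromine and the benzylic ether. It may abstract a hydrogen from the neighbouring ether carbon (1,5-hydrogen shift), or be reduced before bromine transfer, which would cleave the ether or give simple deamination. The fallback brings in the third bromine by electrophilic substitution instead of radical ligand transfer. It sets out from 11 and returns at 13.
- Reductive deamination with tBuONO in THF at 60 °C, where hydrogen abstraction is the wanted outcome, gives bis[2,5-dibromo-3,4-bis(methoxymethoxy)benzyl] ether F5.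
- The freed ring position is para to an acetal oxygen and is brominated with NBS in DMF at rt to 40 °C to give 13.

Step 10. Once the hydroxyl para to C7 is free, acid can ionise the benzylic C7–O bond through a quinone-methide-like cation, so the ether may be scrambled or cleaved while the acetals are removed. The fallback uses this ionisation instead of fighting it. It sets out from 13 and returns at 14.
- Aqueous HCl in THF at 50 °C deliberately hydrolyses all acetals and the ether to 2,3,6-tribromo-4,5-dihydroxybenzyl alcohol F6.
- F6 is re-etherified by acid-catalysed dehydrative self-condensation (catalytic TsOH, dry dioxane, 4 Å molecular sieves, 60 °C) to give 14. With every ring position substituted, C-alkylation is impossible and the symmetrical ether is the only condensation product open to the benzylic cation.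

Further compounds
F1 | step 4 | 5-(hydroxymethyl)-2-(methoxymethoxy)-4-nitrophenol | OCc1cc(O)c(OCOC)cc1[N+](=O)[O-]
F2 | step 4 | 2-bromo-3-(hydroxymethyl)-6-(methoxymethoxy)-4-nitrophenol | OCc1c(Br)c(O)c(OCOC)cc1[N+](=O)[O-]
F3 | step 4 | [2-bromo-3,4-bis(methoxymethoxy)-6-nitrophenyl]methanol | OCc1c(Br)c(OCOC)c(OCOC)cc1[N+](=O)[O-]
F4 | step 4 | 2-bromo-3,4-bis(methoxymethoxy)-6-nitrobenzyl bromide | BrCc1c(Br)c(OCOC)c(OCOC)cc1[N+](=O)[O-]
F5 | step 9 | bis[2,5-dibromo-3,4-bis(methoxymethoxy)benzyl] ether | O(Cc1cc(Br)c(OCOC)c(OCOC)c1Br)Cc1cc(Br)c(OCOC)c(OCOC)c1Br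
F6 | step 10 | 2,3,6-tribromo-4,5-dihydroxybenzyl alcohol | OCc1c(Br)c(O)c(O)c(Br)c1Br
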